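The runs were generated by integration for substances that don't exist, noise included.

Reagent is conserved: what leaves the second phase stands in the first phase, free or reacted.

| flask | starting material | reagent in the second phase | protic impurity | remark | time | volume of the second phase over the first |
|---|---|---|---|---|---|---|
| eta | 0.071 M | 0.102 M | 5.1 mM | run made earlier |  |  |
| epsilon | 0.11 M | 0.102 M | 5.1 mM | run made earlier |  |  |
| flask | 0.051 M | 0.102 M | 5.10 mM |  | 8.0 h | 2.0 |

- eta (time / h: target / %, starting material / %): 0.667: 5.3, 94.2; 1.50: 10.0, 87.6; 3.00: 15.6, 75.7; 5.00: 20.2, 65.3
- epsilon (time / h: target / %, starting material / %): 0.667: 3.7, 95.8; 1.50: 5.9, 91.7; 3.00: 10.6, 84.4; 5.00: 13.6, 74.8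

(scatter of a reading: 0.5 percentage points)

- in the second phase: reagent in the second phase; everything else is in the first
- charges count per volume of the first phase; a concentration in a rate is the amount of a species over the volume of its own phase; every rate counts per litre of the first phase
- on the list of suspects stand: reagent in the reaction phase <-> reagent in the second phase; target <-> isomer of the product; reagent in the reaction phase -> decomposed reagent; starting material + reagent in the reaction phase -> target; reagent in the reaction phase + protic impurity -> quenched reagent; reagent in the reaction phase + target -> over-reacted product
- the earlier runs hold the two phases in the same ratio of volumes as the flask asked about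

- how much target there is at 8.0 h, in percent of the starting material charged
- part of the starting material charged that has reacted at 8.0 h

1. The eta run loses 0.0246 M of starting material by 5.00 h, and the epsilon run loses 0.0277 M. The charge rises by a factor of 1.55, but the loss rises by a factor of 1.13, so I take the crossing of reagent as the rate-limiting step.

2. I assume that the crossing rate follows what stands in the second phase, with [reagent in the reaction phase] staying low. Then d[reagent in the second phase]/dt = −λ[reagent in the second phase], which integrates to its charge times exp(−λt).

3. I count one reagent per starting material lost. The runs then read 0.0553 h⁻¹ and 0.0634 h⁻¹, with mean 0.0594 h⁻¹. This is my drain constant λ, the part of the reservoir that crosses per hour.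

4. For the flask, I reckon that 62.2% of the reservoir stays at 8.0 h, so that 0.0386 M crosses, less than the 0.051 M of starting material. My decision is to keep the charges and the time, and to expect starting material left, with about 75.7% reacted.

5. The forecast gives 21% of target and 59% reacted, below my figure, and says the runs suggest that “supply of reagent from the second phase is limiting”.

The flask gives 30.3% of target and 66.5% reacted.

    reagent in the reaction phase ⇌ reagent in the second phase, rate k1*([reagent in the reaction phase] - [reagent in the second phase]/K1) per volume of the first phase (partition coefficient = 1.75, kL = 0.00380 min⁻¹)
    target ⇌ isomer of the product (K = 1.20, k = 0.00602 min⁻¹)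
    reagent in the reaction phase → decomposed reagent (k = 0.00154 min⁻¹)
    starting material + reagent in the reaction phase → target (k = 3.68 M⁻¹ min⁻¹)
    reagent in the reaction phase + protic impurity → quenched reagent (k = 0.815 M⁻¹ min⁻¹)
    reagent in the reaction phase + target → over-reacted product (k = 1.33 M⁻¹ min⁻¹)

In the flask, 60.3% of the reservoir remains against my 62.2%, and 0.0339 M of starting material has reacted, against 0.0405 M of reagent crossed. The neighbour with 0.031 M of starting material has the same reagent charge and time, so λ again gives 62.2% remaining and 0.0386 M crossed, now more than its charge of starting material. That neighbour shows 61.2% remaining, 89.1% reacted and 23.0% of over-reacted product.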